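Retrosynthetic cuts, in order: the aryl–O bond at C2 (tertiary alkoxide plus a honokiol-derived diaryliodonium salt), the C2–CH3 bond, the two C–CH3 bonds of the carbinol, and last the C5–C6 and C6–C7 bonds, after a ketone has been put back at C5.
Enabling feature: ring B without C6 is the cyclopentanone of the Hajos–Parrish ketone; its ring A enone carbonyl is para to the methyl-bearing carbon just as C2 is para to C4a, and its cyclopentanone carbonyl (C5) is next to the future ester carbon C7.
Forward: ring A and C4a are bought; the five-membered ring is carboxylated and bromomethylated at C7 with the enone masked as a dithiolane; the enone is freed and a Bu3SnH radical chain inserts C6 between C5 and C7, giving six-membered ring B.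
Then: C5 reduction, Li/NH3 reduction, C5 deoxygenation, ester equilibration, MeMgBr, MeTi(OiPr)3, O-arylation and desilylation; the aryl donor is made from honokiol in four steps.
Stereochemistry: C4a comes from ketone 1; C8a from axial protonation in the Li/NH3 reduction (trans fusion); C7 from thermodynamic equilibration of the ester; C2 from equatorial attack of MeTi(OiPr)3, retained in the O-arylation.

Key step: step 5

Labels: the decalin (naphthalene-type) atom numbers of the target are used for all bicyclic intermediates, including the hydrindanes that still lack C6; β is the face of the C4a methyl group, α the opposite face.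
Assumption: the C7 epimers formed in step 5 are not separated before step 11; compounds 9–15 are such mixtures and their SMILES carry no descriptor at C7.

Step 1
Reactants: 1 (S)-(+)-Hajos–Parrish ketone; 2 ethane-1,2-dithiol
Product: 3 C2 spiro-dithiolane of 1 (C1=C8a and the C5 ketone unchanged)
Conditions: HS(CH2)2SH (1.05 equiv), TsOH·H2O (cat.), AcOH, rt
Reagents that add atoms: ethane-1,2-dithiol (2), SCCS
Why: Acid-catalysed dithioketalisation in acetic acid picks the conjugated ketone, which alone ionises to a stabilised allylic thionium ion, over the neopentyl cyclopentanone, and unlike acetal formation with a diol it keeps the double bond at C1=C8a.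

Step 2
Reactants: 3 dithiolane ketone; 4 dimethyl carbonate
Product: 5 C7 methyl ester of 3 (β-keto ester; C7 epimers and enol form)
Conditions: NaH (2.5 equiv), (MeO)2CO (5 equiv), THF, reflux; AcOH
Reagents that add atoms: dimethyl carbonate (4), COC(=O)OC
Why: Crossed Claisen condensation of a ketone enolate with a carbonate, in which C7 is the only position of the C5 ketone that can enolise (C4a is quaternary, the enone is masked) and the product is stored as its stabilised enolate until the quench.

Step 3
Reactants: 5 β-keto ester; 6 dibromomethane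
Product: 7 C7 bromomethyl β-keto ester (CH2Br α, ester β; dithiolane retained)
Conditions: NaH (1.1 equiv), THF, 0 °C; CH2Br2 (10 equiv), DMPU, 60 °C
Reagents that add atoms: dibromomethane (6), BrCBr
Why: C-Alkylation of the β-keto ester enolate with excess CH2Br2, the usual way to Dowd–Beckwith substrates, should occur on the face away from the angular methyl group (CH2Br α), at a centre whose configuration is erased again in step 5.

Step 4
Reactants: 7 bromomethyl dithiolane
Product: 8 methyl (2R,7aS)-2-(bromomethyl)-7a-methyl-1,5-dioxo-2,3,5,6,7,7a-hexahydro-1H-indene-2-carboxylate (free C1=C8a enone)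
Conditions: MeI (10 equiv), CaCO3 (3 equiv), MeCN/H2O 4:1, 45 °C
Reagents that add atoms: water, O
Why: Alkylative hydrolysis of the dithiolane (S-methylation, opening to the allylic thionium ion, capture by water) is neutral enough for the β-keto ester and the neopentyl bromide, finds no enolisable position at the now quaternary C7, and returns the C1=C8a enone that steps 5 and 7 require.

Step 5
Reactants: 8 bromomethyl β-keto ester
Product: 9 methyl (4aS)-4a-methyl-2,5-dioxo-2,3,4,4a,5,6,7,8-octahydronaphthalene-7-carboxylate (C1=C8a enone; both C7 epimers)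
Conditions: Bu3SnH (1.2 equiv) and AIBN (0.1 equiv) added over 6 h, benzene (0.01 M), reflux
Reagents that add atoms: none
Why: The chain starts when Bu3Sn• takes bromine from 8; the primary C6 radical adds to the neighbouring C5 ketone carbonyl (C5–C6 bond), and the resulting cyclopropyloxy radical opens by β-scission of the C5–C7 bond to a tertiary, ester-stabilised C7 radical that is quenched by Bu3SnH. This is the Dowd–Beckwith one-carbon ring expansion of 2-(bromomethyl) cyclic β-keto esters, for which 2-oxocyclopentanecarboxylates are the standard substrates. Ring B is therefore not closed directly: a 3-exo-trig closure onto C=O followed by fragmentation enlarges the five-membered ring to the six-membered one (net 1,2-acyl shift). The one new stereocentre, C7, arises by hydrogen transfer to a planar radical with little facial bias, so both epimers are expected and are converged in step 11, while C4a is not involved. The step needs attack at the ketone and not at the ester carbonyl or the alkene, and it needs rearrangement to outrun direct reduction: the ketone is the more electrophilic carbonyl and only its shift ends in a stabilised radical, the C1=C8a bond is out of 3-exo reach (attack there would be 4-exo or 5-endo, whereas a double bond moved to C8 would open a vinyl shift, which is why the enone was freed first), and slow addition keeps Bu3SnH dilute.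

Step 6
Reactants: 9 enedione ester
Product: 11 5β-hydroxy-4aβ-methyl-2-oxo-2,3,4,4a,5,6,7,8-octahydronaphthalene-7-carboxylic acid (C7 epimers), via 5β-hydroxy enone ester 10 (not isolated)
Conditions: NaBH4 (0.3 equiv), MeOH/CH2Cl2 1:1, −20 °C; acetone; then LiOH (3 equiv), THF/H2O, rt; 1 M HCl to pH 3
Reagents that add atoms: LiOH (hydroxide oxygen of the acid), [Li+].[OH-]
Why: NaBH4 reduces the saturated C5 ketone of Wieland–Miescher-type enediones ahead of the conjugated C2 ketone, hydride entering anti to the axial methyl group to give the equatorial 5β-alcohol (a centre removed in step 10), and saponification in the same flask provides a carboxylate that will withstand Li/NH3.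

Step 7
Reactants: 11 hydroxy enone acid
Product: 12 5β-hydroxy-4aβ-methyl-2-oxo-trans-decahydronaphthalene-7-carboxylic acid (8a-H α; C7 epimers)
Conditions: Li (8 equiv), NH3(l)/THF, −78 °C; isoprene, then NH4Cl; 1 M HCl to pH 3
Reagents that add atoms: none
Why: Dissolving-metal reduction of the 4a-methyl octalone (Birch-type enone reduction) protonates the C8a carbanion axially, anti to the C4a methyl group, which sets the trans ring fusion (8a-H α), while carboxylate and alkoxide are inert and the C2 ketone stays masked as its enolate until the quench.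

Step 8
Reactants: 12 hydroxy keto acid
Product: 13 methyl 5β-hydroxy-2,2-dimethoxy-4aβ-methyl-trans-decahydronaphthalene-7-carboxylate (C7 epimers)
Conditions: HC(OMe)3 (6 equiv), MeOH, TsOH·H2O (5 mol%), 50 °C; Et3N
Reagents that add atoms: methanol, CO; trimethyl orthoformate, COC(OC)OC
Why: Acid-catalysed esterification and ketalisation run together with the orthoformate as water scavenger and leave a compound in which the ester is the only electrophile for step 12 and C7–H the only acidic position for step 11.

Step 9
Reactants: 13 hydroxy ester ketal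
Product: 14 C5 O-(imidazol-1-ylthiocarbonyl) derivative of 13
Conditions: 1,1'-thiocarbonyldiimidazole (2 equiv), DMAP (0.2 equiv), ClCH2CH2Cl, 80 °C
Reagents that add atoms: 1,1'-thiocarbonyldiimidazole, S=C(n1ccnc1)n1ccnc1
Why: Thioacylation of the single free hydroxyl group (first half of a Barton–McCombie deoxygenation) is well precedented for equatorial secondary alcohols next to an angular methyl group, and neither ester nor ketal reacts.

Step 10
Reactants: 14 thiocarbonyl derivative
Product: 15 methyl 2,2-dimethoxy-4aβ-methyl-trans-decahydronaphthalene-7-carboxylate (C5 now CH2; C7 epimers)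
Conditions: Bu3SnH (1.5 equiv), AIBN (0.2 equiv), toluene, 110 °C
Reagents that add atoms: none
Why: Barton–McCombie deoxygenation, in which Bu3Sn• adds to the thiocarbonyl sulfur, the C5–O bond fragments to a secondary radical and this is reduced by Bu3SnH, turns C5 into CH2 without touching another centre.

Step 11
Reactants: 15 ester ketal (C7 epimers)
Product: 16 methyl 2,2-dimethoxy-4aβ-methyl-trans-decahydronaphthalene-7β-carboxylate (equatorial ester, cis to the C4a methyl group)
Conditions: NaOMe (0.5 equiv), MeOH, 65 °C; chromatographic separation, the 7α epimer is resubmitted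
Reagents that add atoms: none
Why: Epimerisation through the ester enolate should take the mixture to its thermodynamic distribution, which in the rigid trans-decalin favours the equatorial 7β ester because the axial epimer has syn-axial contacts to the hydrogens on C5 and C8a, and the separated minor epimer is put through the step again.

Step 12
Reactants: 16 7β ester ketal
Product: 18 7β-(2-hydroxypropan-2-yl)-4aβ-methyl-trans-octahydronaphthalen-2(1H)-one, via ketal carbinol 17 (not isolated)
Conditions: MeMgBr (4 equiv), THF, 0 °C → rt; then 1 M HCl, THF, rt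
Reagents that add atoms: MeMgBr, C[Mg]Br; water, O
Why: Twofold addition of MeMgBr to the ester, the only electrophile present, gives the dimethyl carbinol, and the acidic work-up hydrolyses the dimethyl ketal so that the C2 ketone reappears only after the organometallic reagent is gone.

Step 13
Reactants: 18 keto carbinol
Product: 19 triethylsilyl ether of 18
Conditions: Et3SiCl (2 equiv), imidazole (4 equiv), DMAP (0.2 equiv), DMF, 40 °C
Reagents that add atoms: chlorotriethylsilane, CC[Si](Cl)(CC)CC
Why: Silylation of the only hydroxyl group keeps a second tertiary alkoxide out of step 19, and chloride/imidazole conditions do not convert the ketone into a silyl enol ether.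

Step 14
Reactants: 19 silyloxy ketone
Product: 20 2β,4aβ-dimethyl-7β-[2-(triethylsilyloxy)propan-2-yl]-trans-decahydronaphthalen-2α-ol (axial hydroxyl)
Conditions: MeTi(OiPr)3 (2 equiv, from ClTi(OiPr)3 and MeLi, Et2O, −40 °C), hexane/Et2O, −30 °C → rt; aq NH4Cl
Reagents that add atoms: MeLi, [Li]C (delivered as MeTi(OiPr)3, C[Ti](OC(C)C)(OC(C)C)OC(C)C)
Why: MeTi(OiPr)3 adds to unhindered cyclohexanones with a clear preference for equatorial attack (higher than that of MeLi or MeMgBr), which here places the new methyl group equatorial (β) and the hydroxyl group axial (α) at C2 as the target requires, and it leaves the silyl ether alone.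

Step 15
Reactants: 21 honokiol
Product: 22 4'-O-triisopropylsilyl honokiol (2-hydroxyl free)
Conditions: iPr3SiCl (1.05 equiv), imidazole (2.2 equiv), DMF, 0 °C
Reagents that add atoms: chlorotriisopropylsilane, CC(C)[Si](Cl)(C(C)C)C(C)C
Why: A bulky silyl chloride should react first at the 4'-hydroxyl group, flanked only by the CH2 of an allyl group, and not at the 2-hydroxyl group next to the twisted aryl ring, and regioisomeric or bis-silylated material can be returned to 21 with Bu4NF.

Step 16
Reactants: 22 mono-silyl ether
Product: 23 2-O-triflate of 22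
Conditions: Tf2O (1.2 equiv), pyridine, CH2Cl2, 0 °C
Reagents that add atoms: trifluoromethanesulfonic anhydride, O=S(=O)(OS(=O)(=O)C(F)(F)F)C(F)(F)F
Why: Triflation of the remaining phenol is routine and turns the carbon that will later carry the ether oxygen into a site for carbon–metal exchange.

Step 17
Reactants: 23 aryl triflate
Product: 24 [3',5-diallyl-4'-(triisopropylsilyloxy)biphenyl-2-yl]trimethylstannane
Conditions: Me3SnSnMe3 (1.5 equiv), Pd(PPh3)4 (5 mol%), LiCl (5 equiv), dioxane, 100 °C
Reagents that add atoms: hexamethylditin, C[Sn](C)(C)[Sn](C)(C)C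
Why: Stannylation of an aryl triflate with a distannane under zerovalent palladium catalysis with LiCl (oxidative addition, transmetalation, reductive elimination) is established for ortho-substituted triflates, and in the absence of base the allyl groups have no productive Heck pathway.

Step 18
Reactants: 24 arylstannane
Product: 25 [3',5-diallyl-4'-(triisopropylsilyloxy)biphenyl-2-yl](4-methoxyphenyl)iodonium 4-methylbenzenesulfonate
Conditions: 4-MeOC6H4I(OAc)2 (1.0 equiv), TsOH·H2O (1.0 equiv), MeCN/CH2Cl2, 0 °C, 15 min; then 24, 0 °C → rt
Reagents that add atoms: [bis(acetoxy)iodo]-4-methoxybenzene, COc1ccc(I(OC(C)=O)OC(C)=O)cc1; 4-methylbenzenesulfonic acid monohydrate, Cc1ccc(S(=O)(=O)O)cc1.O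
Why: Tin-to-iodine exchange between an arylstannane and a hydroxy(tosyloxy)iodoarene generated in the flask is a mild, known entry to unsymmetrical diaryliodonium salts that should be much faster at 0 °C than attack of the trivalent iodine electrophile on unactivated terminal alkenes, and the 4-methoxyphenyl group is chosen as the ligand that is not transferred.

Step 19
Reactants: 20 tertiary alcohol; 25 diaryliodonium salt
Product: 26 bis-silyl ether of the target (2α-aryloxy; 4'-O-triisopropylsilyl; side-chain O-triethylsilyl)
Conditions: NaH (1.2 equiv), toluene, rt, 1 h; then 25 (1.3 equiv), rt → 40 °C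
Reagents that add atoms: none
Why: Metal-free O-arylation of tertiary alkoxides with diaryliodonium salts (ligand exchange at iodine followed by ligand coupling) is a known route to congested tert-alkyl aryl ethers, in which the ortho-substituted biaryl unit should be transferred in preference to the electron-rich 4-methoxyphenyl ligand, and because the C2–O bond is not involved the axial configuration of 20 is retained.

Step 20
Reactants: 26 bis-silyl ether
Product: 27 target, 3',5-diallyl-2-{[7β-(2-hydroxypropan-2-yl)-2β,4aβ-dimethyl-trans-decahydronaphthalen-2α-yl]oxy}biphenyl-4'-ol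
Conditions: Bu4NF (3 equiv), THF, rt → 40 °C; aq NH4Cl
Reagents that add atoms: none
Why: Fluoride removes the aryl triisopropylsilyl ether and the tertiary triethylsilyl ether in one operation under non-acidic conditions, which spares the acid-labile tert-alkyl aryl ether and the allyl groups.

Compound list
1 | (S)-(+)-Hajos–Parrish ketone, (7aS)-7a-methyl-2,3,7,7a-tetrahydro-1H-indene-1,5(6H)-dione | O=C1CC[C@]2(C)C(=O)CCC2=C1 | starting material
2 | ethane-1,2-dithiol | SCCS | starting material
3 | (7a'S)-7a'-methyl-2',3',7',7a'-tetrahydrospiro[1,3-dithiolane-2,5'-inden]-1'(6'H)-one (enone carbonyl of 1 as dithiolane) | C1CSC2(S1)CC[C@]1(C)C(=O)CCC1=C2 | intermediate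
4 | dimethyl carbonate | COC(=O)OC | starting material
5 | methyl ester of 3 carboxylated at C7 (β-keto ester, C7 epimers and enol) | C1CSC2(S1)CC[C@]1(C)C(=O)C(C(=O)OC)CC1=C2 | intermediate
6 | dibromomethane | BrCBr | starting material
7 | C7-(bromomethyl) derivative of 5 (CH2Br trans, ester cis to the C4a methyl group) | C1CSC2(S1)CC[C@]1(C)C(=O)[C@@](CBr)(C(=O)OC)CC1=C2 | intermediate
8 | methyl (2R,7aS)-2-(bromomethyl)-7a-methyl-1,5-dioxo-2,3,5,6,7,7a-hexahydro-1H-indene-2-carboxylate | O=C1CC[C@]2(C)C(=O)[C@@](CBr)(C(=O)OC)CC2=C1 | intermediate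
9 | methyl (4aS)-4a-methyl-2,5-dioxo-2,3,4,4a,5,6,7,8-octahydronaphthalene-7-carboxylate (C7 epimers) | O=C1CC[C@]2(C)C(=O)CC(C(=O)OC)CC2=C1 | intermediate
10 | methyl 5β-hydroxy-4aβ-methyl-2-oxo-2,3,4,4a,5,6,7,8-octahydronaphthalene-7-carboxylate (C7 epimers; not isolated) | O=C1CC[C@]2(C)[C@@H](O)CC(C(=O)OC)CC2=C1 | intermediate
11 | 5β-hydroxy-4aβ-methyl-2-oxo-2,3,4,4a,5,6,7,8-octahydronaphthalene-7-carboxylic acid (C7 epimers) | O=C1CC[C@]2(C)[C@@H](O)CC(C(=O)O)CC2=C1 | intermediate
12 | 5β-hydroxy-4aβ-methyl-2-oxo-trans-decahydronaphthalene-7-carboxylic acid (8a-H α; C7 epimers) | O=C1CC[C@]2(C)[C@@H](O)CC(C(=O)O)C[C@H]2C1 | intermediate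
13 | methyl 5β-hydroxy-2,2-dimethoxy-4aβ-methyl-trans-decahydronaphthalene-7-carboxylate (C7 epimers) | COC1(OC)CC[C@]2(C)[C@@H](O)CC(C(=O)OC)C[C@H]2C1 | intermediate
14 | methyl 5β-[(imidazol-1-ylthiocarbonyl)oxy]-2,2-dimethoxy-4aβ-methyl-trans-decahydronaphthalene-7-carboxylate (C7 epimers) | COC1(OC)CC[C@]2(C)[C@@H](OC(=S)n3ccnc3)CC(C(=O)OC)C[C@H]2C1 | intermediate
15 | methyl 2,2-dimethoxy-4aβ-methyl-trans-decahydronaphthalene-7-carboxylate (C7 epimers) | COC1(OC)CC[C@]2(C)CCC(C(=O)OC)C[C@H]2C1 | intermediate
16 | methyl 2,2-dimethoxy-4aβ-methyl-trans-decahydronaphthalene-7β-carboxylate (equatorial ester) | COC1(OC)CC[C@]2(C)CC[C@@H](C(=O)OC)C[C@H]2C1 | intermediate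
17 | 2-(7,7-dimethoxy-4aβ-methyl-trans-decahydronaphthalen-2β-yl)propan-2-ol, in route labels the 7β-carbinol 2,2-dimethyl ketal (not isolated) | COC1(OC)CC[C@]2(C)CC[C@@H](C(C)(C)O)C[C@H]2C1 | intermediate
18 | 7β-(2-hydroxypropan-2-yl)-4aβ-methyl-trans-octahydronaphthalen-2(1H)-one | O=C1CC[C@]2(C)CC[C@@H](C(C)(C)O)C[C@H]2C1 | intermediate
19 | 4aβ-methyl-7β-[2-(triethylsilyloxy)propan-2-yl]-trans-octahydronaphthalen-2(1H)-one | O=C1CC[C@]2(C)CC[C@@H](C(C)(C)O[Si](CC)(CC)CC)C[C@H]2C1 | intermediate
20 | 2β,4aβ-dimethyl-7β-[2-(triethylsilyloxy)propan-2-yl]-trans-decahydronaphthalen-2α-ol (axial OH) | O[C@]1(C)CC[C@]2(C)CC[C@@H](C(C)(C)O[Si](CC)(CC)CC)C[C@H]2C1 | intermediate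
21 | honokiol, 3',5-diallylbiphenyl-2,4'-diol | C=CCc1ccc(O)c(-c2ccc(O)c(CC=C)c2)c1 | starting material
22 | 3',5-diallyl-4'-(triisopropylsilyloxy)biphenyl-2-ol | C=CCc1ccc(O)c(-c2ccc(O[Si](C(C)C)(C(C)C)C(C)C)c(CC=C)c2)c1 | intermediate
23 | 3',5-diallyl-4'-(triisopropylsilyloxy)biphenyl-2-yl trifluoromethanesulfonate | C=CCc1ccc(OS(=O)(=O)C(F)(F)F)c(-c2ccc(O[Si](C(C)C)(C(C)C)C(C)C)c(CC=C)c2)c1 | intermediate
24 | [3',5-diallyl-4'-(triisopropylsilyloxy)biphenyl-2-yl]trimethylstannane | C=CCc1ccc([Sn](C)(C)C)c(-c2ccc(O[Si](C(C)C)(C(C)C)C(C)C)c(CC=C)c2)c1 | intermediate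
25 | [3',5-diallyl-4'-(triisopropylsilyloxy)biphenyl-2-yl](4-methoxyphenyl)iodonium 4-methylbenzenesulfonate | C=CCc1ccc([I+]c2ccc(OC)cc2)c(-c2ccc(O[Si](C(C)C)(C(C)C)C(C)C)c(CC=C)c2)c1.Cc1ccc(S(=O)(=O)[O-])cc1 | intermediate
26 | 4'-O-triisopropylsilyl, side-chain O-triethylsilyl ether of the target | C=CCc1ccc(O[C@]2(C)CC[C@]3(C)CC[C@@H](C(C)(C)O[Si](CC)(CC)CC)C[C@H]3C2)c(-c2ccc(O[Si](C(C)C)(C(C)C)C(C)C)c(CC=C)c2)c1 | intermediate
27 | 3',5-diallyl-2-{[7β-(2-hydroxypropan-2-yl)-2β,4aβ-dimethyl-trans-decahydronaphthalen-2α-yl]oxy}biphenyl-4'-ol (CNP0342687.1) | C=CCc1ccc(O[C@]2(C)CC[C@]3(C)CC[C@@H](C(C)(C)O)C[C@H]3C2)c(-c2ccc(O)c(CC=C)c2)c1 | target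

Total: 20 steps. Longest linear sequence: 16 steps (steps 1–14, 19 and 20); steps 15–18 are the four-step branch from honokiol.

Steps most likely to fail

Step 19 (O-arylation). Ligand coupling at the crowded axial alkoxide may be slow, so that aryne formation from 25, transfer of the 4-methoxyphenyl ligand or simple decomposition of the salt takes over. The fallback forms the C2–O bond by substitution with inversion and uses the phenol as nucleophile. It sets out from ketone 19. MeLi in the presence of methylaluminium bis(2,6-di-tert-butyl-4-methylphenoxide) (toluene, −78 °C) forces axial attack and should give the C2-epimeric alcohol F1 (2β-hydroxy, 2α-methyl). n-BuLi and Ph2PCl convert it into the alkyl diphenylphosphinite F2. Oxidation–reduction condensation of F2 with phenol 22 and tetrafluoro-1,4-benzoquinone (CH2Cl2, rt), a known way to tert-alkyl aryl ethers with inversion at carbon, would then give 26, where the route is rejoined before step 20.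

Step 5 (radical ring expansion). The primary radical may be reduced before it rearranges, leaving a C7 methyl group, or the chain may be diverted by the enone. The fallback is the polar counterpart of the same one-carbon insertion and sets out from β-keto ester 5. MeI/CaCO3 in aqueous MeCN frees the enone to give the β-keto ester F3. EtZnCH2I (from Et2Zn and CH2I2, CH2Cl2, 0 °C → rt) then effects the known chain extension of β-keto esters to γ-keto esters: the carbenoid carbon is attached at C7, closes onto the C5 carbonyl to a cyclopropoxide, and the C5–C7 bond opens. On this cyclic substrate that is the same ring expansion, and protonation gives 9, where the route is rejoined before step 6.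

Step 15 (mono-silylation of honokiol). Discrimination between the two phenols may be poor, giving mixtures of the 4'-O-silyl, 2-O-silyl and bis-silyl ethers. The fallback blocks the ring B phenol through its ortho-allyl group and sets out from honokiol 21. I2/NaHCO3 (MeCN, 0 °C) should give, by 5-exo iodoetherification, the 2-(iodomethyl)-2,3-dihydrobenzofuran F4, in which only the ring A phenol is free. Tf2O/pyridine gives the triflate F5. Zn dust in AcOH/EtOH reopens the iodo ether by reductive elimination to 2-O-triflyl honokiol F6. iPr3SiCl/imidazole then gives 23, where the route is rejoined before step 17.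

Further compounds
F1 | step 19 | 2α,4aβ-dimethyl-7β-[2-(triethylsilyloxy)propan-2-yl]-trans-decahydronaphthalen-2β-ol (C2 epimer of 20, equatorial OH) | O[C@@]1(C)CC[C@]2(C)CC[C@@H](C(C)(C)O[Si](CC)(CC)CC)C[C@H]2C1
F2 | step 19 | diphenylphosphinite of F1 | c1ccccc1P(c1ccccc1)O[C@@]1(C)CC[C@]2(C)CC[C@@H](C(C)(C)O[Si](CC)(CC)CC)C[C@H]2C1
F3 | step 5 | methyl (7aS)-7a-methyl-1,5-dioxo-2,3,5,6,7,7a-hexahydro-1H-indene-2-carboxylate (C2 epimers and enol) | O=C1CC[C@]2(C)C(=O)C(C(=O)OC)CC2=C1
F4 | step 15 | 4-allyl-2-[2-(iodomethyl)-2,3-dihydrobenzofuran-5-yl]phenol (racemic at the new centre) | C=CCc1ccc(O)c(-c2ccc3OC(CI)Cc3c2)c1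
F5 | step 15 | 4-allyl-2-[2-(iodomethyl)-2,3-dihydrobenzofuran-5-yl]phenyl trifluoromethanesulfonate | C=CCc1ccc(OS(=O)(=O)C(F)(F)F)c(-c2ccc3OC(CI)Cc3c2)c1
F6 | step 15 | 3',5-diallyl-4'-hydroxybiphenyl-2-yl trifluoromethanesulfonate | C=CCc1ccc(OS(=O)(=O)C(F)(F)F)c(-c2ccc(O)c(CC=C)c2)c1
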